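**Retrosynthetic overview**

1. The target is ent-labda-8(17),13(16),14-trien-19-yl (E)-4-coumarate. The last bonds made are the C19–O ester, C8=C17 (Wittig), and the side-chain bonds C11–C12 and C13–C14 (conjugate 2-bromoallylation of a 9(11)-en-8-one, then Stille vinylation).
2. Ring A is made last. Its C3–C4 bond is formed by an Ireland–Claisen ring contraction of a δ-lactone (C4–C18(=O)–O–C1–C10–C5) that carries the vinyl group C2=C3 on C1. The same step sets quaternary C4 and leaves C1=C2 (hydrogenated later) and the C18 carboxyl (reduced to the 4-methyl group).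
3. Enabling feature: this temporary lactone ring, trans-fused to ring B across C5–C10, holds the ketene acetal C4=C18 and the allyl unit C1–C2=C3 in a boat. Because of the trans fusion only the C1 epimer with vinyl cis to the C10 methyl can react; the lactone carbon C18 then ends equatorial and the CH2O arm (C19) axial, as the target requires.
4. The lactone comes from a C10 allyl group (C1–C3) and a C5 acetic acid arm (C4, C18) by palladium-catalysed allylic C–H lactonisation; C19 is added by enolate alkylation.
5. Ring B comes first, from an anisole: Birch reduction, enantioselective isomerisation to a 4-substituted 3-methylcyclohexenone (sets C5), Hosomi–Sakurai allylation (sets quaternary C10). Ring order: B, temporary lactone, A.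

Key step: step 9

Remark: labdane numbering (C1–C20) is used throughout and "ent" denotes the spatial series of the target (4R,5S,9R,10S); 2-(4-methoxy-2-methylphenyl)acetic acid, (2-bromoallyl)trimethylsilane, (triisopropylsiloxy)methyl chloride and (E)-4-acetoxycinnamic acid are taken as catalogue compounds.

**Route**

Step 1
Reactants: 1 2-(4-methoxy-2-methylphenyl)acetic acid
Product: 3 2-(2-methyl-4-oxocyclohex-1-en-1-yl)acetic acid, via Birch dihydroanisole acid 2 (not isolated)
Conditions: Li, NH3(l), t-BuOH, THF, −78 °C; NH4Cl; then (CO2H)2, MeOH–H2O, rt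
Reagents that add atoms: water O
Why: Birch reduction puts the two new sp3 carbons at the unsubstituted ortho and meta positions, so the enol ether and the tetrasubstituted C5=C10 double bond remain, and mild enol-ether hydrolysis should give the β,γ-unsaturated ketone without conjugation.

Step 2
Reactants: 3 2-(2-methyl-4-oxocyclohex-1-en-1-yl)acetic acid
Product: 4 methyl 2-(2-methyl-4-oxocyclohex-1-en-1-yl)acetate
Conditions: Me3SiCHN2, PhMe–MeOH, 0 °C
Reagents that add atoms: (trimethylsilyl)diazomethane C[Si](C)(C)C=[N+]=[N-]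
Why: Esterification with a diazoalkane is neutral and should leave the deconjugated enone untouched.

Step 3
Reactants: 4 methyl 2-(2-methyl-4-oxocyclohex-1-en-1-yl)acetate
Product: 5 methyl 2-[(1R)-2-methyl-4-oxocyclohex-2-en-1-yl]acetate
Conditions: cinchona-derived 9-amino-9-deoxy-epi-alkaloid primary amine (10 mol %, pseudo-enantiomer chosen for R), ArCO2H (20 mol %), PhMe, −20 °C
Reagents that add atoms: none
Why: Enantioselective amine-catalysed isomerisation of a Birch-derived β,γ-unsaturated cyclohexenone: the chiral primary amine forms a dienamine by loss of a C9 proton and its protonated quinuclidine delivers the proton to one face of C5, which sets the C5 stereocentre.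

Step 4
Reactants: 5 methyl 2-[(1R)-2-methyl-4-oxocyclohex-2-en-1-yl]acetate
Product: 7 methyl 2-[(1R,2R,3R)-2-allyl-3-(benzyloxymethyl)-2-methyl-4-oxocyclohexyl]acetate, via trichlorotitanium enolate 6 (not isolated)
Conditions: CH2=CHCH2SiMe3, TiCl4, CH2Cl2, −78 °C; then BnOCH2Cl, −78 → −20 °C; H2O
Reagents that add atoms: allyltrimethylsilane C=CC[Si](C)(C)C; benzyl chloromethyl ether ClCOCc1ccccc1
Why: Hosomi–Sakurai conjugate allylation should add the allyl group to C10 anti to the C5 substituent (axial attack), setting quaternary C10 trans to the acetate arm, and the titanium enolate is then alkylated regiospecifically at C9 by the α-chloro ether; the C9 configuration does not matter because C9 becomes trigonal again in step 13.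

Step 5
Reactants: 7 methyl 2-[(1R,2R,3R)-2-allyl-3-(benzyloxymethyl)-2-methyl-4-oxocyclohexyl]acetate
Product: 8 methyl 11-benzyloxy-8,8-(ethylenedioxy)-12,13,14,15,16,17,19-heptanor-3,4-seco-ent-labd-2-en-18-oate
Conditions: (Me3SiOCH2)2, Me3SiOTf (5 mol %), CH2Cl2, −78 → −20 °C
Reagents that add atoms: 1,2-bis(trimethylsilyloxy)ethane C[Si](C)(C)OCCO[Si](C)(C)C
Why: Ketalisation with the bis-silyl glycol ether under silyl triflate catalysis protects the C8 ketone at low temperature, so the β-benzyloxy ketone should not eliminate.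

Step 6
Reactants: 8 methyl 11-benzyloxy-8,8-(ethylenedioxy)-12,13,14,15,16,17,19-heptanor-3,4-seco-ent-labd-2-en-18-oate
Product: 9 11-benzyloxy-8,8-(ethylenedioxy)-12,13,14,15,16,17,19-heptanor-3,4-seco-ent-labd-2-en-18-oic acid
Conditions: LiOH, THF–H2O, rt; then 1 M HCl to pH 4, 0 °C
Reagents that add atoms: lithium hydroxide [Li+].[OH-]
Why: Ester hydrolysis of the unhindered methyl ester frees the carboxylic acid needed as internal nucleophile in step 7; ketal and benzyl ether are base-stable.

Step 7
Reactants: 9 11-benzyloxy-8,8-(ethylenedioxy)-12,13,14,15,16,17,19-heptanor-3,4-seco-ent-labd-2-en-18-oic acid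
Product: 10 11-benzyloxy-8,8-(ethylenedioxy)-12,13,14,15,16,17,19-heptanor-3,4-seco-ent-labd-2-en-18,1-olide (vinyl on C1 cis to the C10 methyl)
Conditions: Pd(OAc)2, 1,2-bis(phenylsulfinyl)ethane (10 mol % each), (salen)CrCl (10 mol %), 1,4-benzoquinone (2 equiv), 1,4-dioxane, 45 °C
Reagents that add atoms: none
Why: Allylic C–H oxidation with the divalent palladium/bis-sulfoxide catalyst gives a π-allylpalladium from the C10 allyl group that the tethered carboxylate captures at the internal carbon C1 (six- rather than eight-membered lactone), and a chair-like C–O bond-forming transition state with the remaining vinyl group equatorial should place the vinyl group cis to the axial C10 methyl.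

Step 8
Reactants: 10 the vinyl lactone
Product: 12 11-benzyloxy-8,8-(ethylenedioxy)-19-(triisopropylsilyloxy)-12,13,14,15,16,17-hexanor-3,4-seco-ent-labd-2-en-18,1-olide, via lactone lithium enolate 11 (not isolated)
Conditions: LiN(iPr)2, THF, −78 °C; (iPr)3SiOCH2Cl, −78 → −40 °C
Reagents that add atoms: (triisopropylsiloxy)methyl chloride CC(C)[Si](OCCl)(C(C)C)C(C)C
Why: Enolate alkylation of the lactone with the reactive α-chloro ether introduces C19 already protected as its silyl ether; the C4 configuration is irrelevant because C4 becomes trigonal in step 9.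

Step 9
Reactants: 12 the 19-silyloxy lactone
Product: 15 11-benzyloxy-8,8-(ethylenedioxy)-19-(triisopropylsilyloxy)-12,13,14,15,16,17-hexanor-ent-labd-1-en-18-ol, via silyl ketene acetal 13 (not isolated), via trimethylsilyl ester 14 (not isolated)
Conditions: LiN(iPr)2, Me3SiCl–Et3N, THF, −78 °C → rt; PhMe, 110 °C; then LiAlH4, THF, 0 °C
Reagents that add atoms: none
Why: Deprotonation of 12 at C4 in the presence of Me3SiCl gives the ring-constrained silyl ketene acetal 13 (C4=C18), and the Ireland–Claisen [3,3] shift then forms C3–C4, breaks C1–O and moves the double bond to C1=C2, so that the δ-lactone contracts to carbocyclic ring A. The closest known reaction type is the Ireland–Claisen rearrangement of 6-alkenyl δ-lactone and 1,4-dioxan-2-one silyl ketene acetals to cyclohex-3-enecarboxylic and dihydropyran-2-carboxylic acids through boat transition states. Ring A closes in a pericyclic mode: the six atoms C4=C18–O–C1–C2=C3 react suprafacially within a bicyclo[2.2.2]-like boat whose third bridge is the C5–C10 bond of ring B. The only new stereocentre, quaternary C4, is fixed by chirality transfer from C1: because the lactone is trans-fused to ring B, the boat that aligns the C1–O bond with the ketene-acetal π system has the vinyl group axial and cis to the C10 methyl, C3 bonds to that face, and the former lactone carbon C18 ends equatorial (later the 4-methyl) while the CH2OSi(iPr)3 arm ends axial, cis to C20 (later C19). The step needs enolisation without loss of the β-silyloxy group, which in-situ silylation at −78 °C should secure, and the right C1 epimer, which step 7 provides; both C4 epimers of 12 converge on the same ketene acetal. LiAlH4 added to the cooled solution reduces silyl ester 14 to the neopentyl alcohol 15, and the aluminium alkoxide is quenched cold to avoid silyl migration.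

Step 10
Reactants: 15 the 18-alcohol
Product: 17 11-benzyloxy-8,8-(ethylenedioxy)-19-(triisopropylsilyloxy)-12,13,14,15,16,17-hexanor-ent-labd-1-ene, via neopentyl triflate 16 (not isolated)
Conditions: Tf2O, pyridine, CH2Cl2, −30 °C; then LiEt3BH, THF, 0 °C → rt
Reagents that add atoms: none
Why: Triflation and hydride displacement of the primary sulfonate with LiEt3BH should turn the former lactone carbon C18 into the equatorial C4 methyl group; the neopentyl triflate has no β-hydrogen to eliminate.

Step 11
Reactants: 17 the ring-A alkene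
Product: 18 8,8-(ethylenedioxy)-19-(triisopropylsilyloxy)-12,13,14,15,16,17-hexanor-ent-labdan-11-ol
Conditions: H2 (1 atm), Pd/C, EtOAc–EtOH, rt
Reagents that add atoms: none
Why: Heterogeneous hydrogenation saturates the cis-disubstituted C1=C2 bond and hydrogenolysis removes the benzyl ether in the same operation, while ketal and silyl ether should survive.

Step 12
Reactants: 18 the 11-alcohol ketal
Product: 19 11-hydroxy-19-(triisopropylsilyloxy)-12,13,14,15,16,17-hexanor-ent-labdan-8-one
Conditions: 1 M HCl, THF, rt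
Reagents that add atoms: water O
Why: Ketal hydrolysis with dilute aqueous acid frees the C8 ketone and should leave the hindered neopentyl triisopropylsilyl ether intact.

Step 13
Reactants: 19 the β-hydroxy ketone
Product: 21 19-(triisopropylsilyloxy)-12,13,14,15,16,17-hexanor-ent-labd-9(11)-en-8-one, via C11 mesylate 20 (not isolated)
Conditions: MsCl, Et3N, CH2Cl2, 0 °C; then DBU, rt
Reagents that add atoms: none
Why: Mesylation of the only free hydroxyl and E1cB β-elimination of the β-mesyloxy ketone should give the exocyclic enone.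

Step 14
Reactants: 21 the exocyclic enone
Product: 22 13-bromo-19-(triisopropylsilyloxy)-14,15,17-trinor-ent-labd-13(16)-en-8-one
Conditions: CH2=C(Br)CH2SiMe3, TiCl4, CH2Cl2, −78 °C; H2O; then K2CO3 (cat.), MeOH, rt
Reagents that add atoms: (2-bromoallyl)trimethylsilane C=C(Br)C[Si](C)(C)C
Why: Hosomi–Sakurai conjugate addition of the 2-bromoallylsilane to the unhindered exocyclic enone forms the C11–C12 bond, and protonation followed by base equilibration should place the side chain equatorial at C9, cis to the C10 methyl, which sets C9 under thermodynamic control.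

Step 15
Reactants: 22 the bromoalkenyl ketone
Product: 23 19-(triisopropylsilyloxy)-17-nor-ent-labda-13(16),14-dien-8-one
Conditions: Bu3SnCH=CH2, Pd(PPh3)4 (5 mol %), PhMe, 90 °C
Reagents that add atoms: tributyl(vinyl)stannane C=C[Sn](CCCC)(CCCC)CCCC
Why: Stille coupling of the 2-bromoalkene with the vinylstannane under neutral conditions should build the 2-substituted 1,3-diene without disturbing the epimerisable C9 centre.

Step 16
Reactants: 23 the dienyl ketone
Product: 24 19-(triisopropylsilyloxy)-ent-labda-8(17),13(16),14-triene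
Conditions: Ph3PCH3Br, KOtBu, PhMe, 80 °C
Reagents that add atoms: methyltriphenylphosphonium bromide C[P+](c1ccccc1)(c1ccccc1)c1ccccc1.[Br-]
Why: Wittig methylenation of the hindered C8 ketone at elevated temperature installs the exocyclic C8=C17 bond, and C9 keeps its thermodynamically preferred equatorial configuration.

Step 17
Reactants: 24 the triene silyl ether
Product: 25 ent-labda-8(17),13(16),14-trien-19-ol
Conditions: Bu4NF, THF, 50 °C
Reagents that add atoms: none
Why: Fluoride-induced desilylation should free the axial C19 hydroxyl without touching the triene.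

Step 18
Reactants: 25 ent-labda-8(17),13(16),14-trien-19-ol; 26 (E)-4-acetoxycinnamic acid
Product: 28 ent-labda-8(17),13(16),14-trien-19-yl (E)-4-acetoxycinnamate, via (E)-4-acetoxycinnamoyl chloride 27 (not isolated)
Conditions: 26, (COCl)2, DMF (cat.), CH2Cl2, 0 °C → rt; then 25, Et3N, DMAP (cat.), CH2Cl2, rt
Reagents that add atoms: none
Why: DMAP-catalysed acylation of the hindered neopentyl alcohol with the acid chloride (nucleophilic acyl substitution) should attach the cinnamate with its E double bond intact, the phenol being masked as the acetate.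

Step 19
Reactants: 28 ent-labda-8(17),13(16),14-trien-19-yl (E)-4-acetoxycinnamate
Product: 29 ent-labda-8(17),13(16),14-trien-19-yl (E)-4-hydroxycinnamate (CNP0131099.1)
Conditions: K2CO3 (cat.), MeOH, 0 °C
Reagents that add atoms: none
Why: Base-catalysed transesterification with methanol cleaves the aryl acetate much faster than the hindered neopentyl cinnamate and should release the phenol of the target.

**Compound list**

1 | 2-(4-methoxy-2-methylphenyl)acetic acid | COc1ccc(CC(=O)O)c(C)c1 | starting material
2 | 2-(4-methoxy-2-methylcyclohexa-1,4-dien-1-yl)acetic acid (not isolated) | COC1=CCC(CC(=O)O)=C(C)C1 | intermediate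
3 | 2-(2-methyl-4-oxocyclohex-1-en-1-yl)acetic acid | O=C1CCC(CC(=O)O)=C(C)C1 | intermediate
4 | methyl 2-(2-methyl-4-oxocyclohex-1-en-1-yl)acetate | O=C1CCC(CC(=O)OC)=C(C)C1 | intermediate
5 | methyl 2-[(1R)-2-methyl-4-oxocyclohex-2-en-1-yl]acetate | O=C1CC[C@H](CC(=O)OC)C(C)=C1 | intermediate
6 | trichlorotitanium enolate of the 10-allyl ketone (not isolated) | C=CC[C@]1(C)[C@@H](CC(=O)OC)CCC(O[Ti](Cl)(Cl)Cl)=C1 | intermediate
7 | methyl 2-[(1R,2R,3R)-2-allyl-3-(benzyloxymethyl)-2-methyl-4-oxocyclohexyl]acetate (allyl trans to the acetate arm; CH2OBn cis to the ring methyl) | c1ccccc1COC[C@@H]2C(=O)CC[C@H](CC(=O)OC)[C@@]2(C)CC=C | intermediate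
8 | methyl 11-benzyloxy-8,8-(ethylenedioxy)-12,13,14,15,16,17,19-heptanor-3,4-seco-ent-labd-2-en-18-oate | c1ccccc1COC[C@@H]2C3(OCCO3)CC[C@H](CC(=O)OC)[C@@]2(C)CC=C | intermediate
9 | 11-benzyloxy-8,8-(ethylenedioxy)-12,13,14,15,16,17,19-heptanor-3,4-seco-ent-labd-2-en-18-oic acid | c1ccccc1COC[C@@H]2C3(OCCO3)CC[C@H](CC(=O)O)[C@@]2(C)CC=C | intermediate
10 | 11-benzyloxy-8,8-(ethylenedioxy)-12,13,14,15,16,17,19-heptanor-3,4-seco-ent-labd-2-en-18,1-olide (trans-fused δ-lactone; vinyl on C1 cis to C20) | c1ccccc1COC[C@@H]2C3(OCCO3)CC[C@@H]4CC(=O)O[C@H](C=C)[C@@]24C | intermediate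
11 | lithium enolate of lactone 10 (not isolated) | c1ccccc1COC[C@@H]2C3(OCCO3)CC[C@@H]4C=C(O[Li])O[C@H](C=C)[C@@]24C | intermediate
12 | 11-benzyloxy-8,8-(ethylenedioxy)-19-(triisopropylsilyloxy)-12,13,14,15,16,17-hexanor-3,4-seco-ent-labd-2-en-18,1-olide (C4 epimers, both used) | c1ccccc1COC[C@@H]2C3(OCCO3)CC[C@@H]4C(CO[Si](C(C)C)(C(C)C)C(C)C)C(=O)O[C@H](C=C)[C@@]24C | intermediate
13 | trimethylsilyl ketene acetal of 12, C4=C18 (not isolated) | c1ccccc1COC[C@@H]2C3(OCCO3)CC[C@@H]4C(CO[Si](C(C)C)(C(C)C)C(C)C)=C(O[Si](C)(C)C)O[C@H](C=C)[C@@]24C | intermediate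
14 | trimethylsilyl 11-benzyloxy-8,8-(ethylenedioxy)-19-(triisopropylsilyloxy)-12,13,14,15,16,17-hexanor-ent-labd-1-en-18-oate (not isolated) | c1ccccc1COC[C@@H]1C3(OCCO3)CC[C@@H]2[C@](C(=O)O[Si](C)(C)C)(CO[Si](C(C)C)(C(C)C)C(C)C)CC=C[C@@]12C | intermediate
15 | 11-benzyloxy-8,8-(ethylenedioxy)-19-(triisopropylsilyloxy)-12,13,14,15,16,17-hexanor-ent-labd-1-en-18-ol (trans-decalin; C19 axial, cis to C20) | c1ccccc1COC[C@@H]1C3(OCCO3)CC[C@@H]2[C@](CO)(CO[Si](C(C)C)(C(C)C)C(C)C)CC=C[C@@]12C | intermediate
16 | 18-trifluoromethanesulfonate of 15 (not isolated) | c1ccccc1COC[C@@H]1C3(OCCO3)CC[C@@H]2[C@](COS(=O)(=O)C(F)(F)F)(CO[Si](C(C)C)(C(C)C)C(C)C)CC=C[C@@]12C | intermediate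
17 | 11-benzyloxy-8,8-(ethylenedioxy)-19-(triisopropylsilyloxy)-12,13,14,15,16,17-hexanor-ent-labd-1-ene | c1ccccc1COC[C@@H]1C3(OCCO3)CC[C@@H]2[C@](C)(CO[Si](C(C)C)(C(C)C)C(C)C)CC=C[C@@]12C | intermediate
18 | 8,8-(ethylenedioxy)-19-(triisopropylsilyloxy)-12,13,14,15,16,17-hexanor-ent-labdan-11-ol | OC[C@@H]1C3(OCCO3)CC[C@@H]2[C@](C)(CO[Si](C(C)C)(C(C)C)C(C)C)CCC[C@@]12C | intermediate
19 | 11-hydroxy-19-(triisopropylsilyloxy)-12,13,14,15,16,17-hexanor-ent-labdan-8-one | OC[C@@H]1C(=O)CC[C@@H]2[C@](C)(CO[Si](C(C)C)(C(C)C)C(C)C)CCC[C@@]12C | intermediate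
20 | 11-methanesulfonate of 19 (not isolated) | CS(=O)(=O)OC[C@@H]1C(=O)CC[C@@H]2[C@](C)(CO[Si](C(C)C)(C(C)C)C(C)C)CCC[C@@]12C | intermediate
21 | 19-(triisopropylsilyloxy)-12,13,14,15,16,17-hexanor-ent-labd-9(11)-en-8-one | C=C1C(=O)CC[C@@H]2[C@](C)(CO[Si](C(C)C)(C(C)C)C(C)C)CCC[C@@]12C | intermediate
22 | 13-bromo-19-(triisopropylsilyloxy)-14,15,17-trinor-ent-labd-13(16)-en-8-one (side chain at C9 equatorial, cis to C20) | C=C(Br)CC[C@@H]1C(=O)CC[C@@H]2[C@](C)(CO[Si](C(C)C)(C(C)C)C(C)C)CCC[C@@]12C | intermediate
23 | 19-(triisopropylsilyloxy)-17-nor-ent-labda-13(16),14-dien-8-one | C=CC(=C)CC[C@@H]1C(=O)CC[C@@H]2[C@](C)(CO[Si](C(C)C)(C(C)C)C(C)C)CCC[C@@]12C | intermediate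
24 | 19-(triisopropylsilyloxy)-ent-labda-8(17),13(16),14-triene | C=CC(=C)CC[C@@H]1C(=C)CC[C@@H]2[C@](C)(CO[Si](C(C)C)(C(C)C)C(C)C)CCC[C@@]12C | intermediate
25 | (4R,5S,9R,10S)-labda-8(17),13(16),14-trien-19-ol (ent-labdatrienol) | C=CC(=C)CC[C@@H]1C(=C)CC[C@@H]2[C@](C)(CO)CCC[C@@]12C | intermediate
26 | (E)-4-acetoxycinnamic acid | CC(=O)Oc1ccc(/C=C/C(=O)O)cc1 | starting material
27 | (E)-4-acetoxycinnamoyl chloride (not isolated) | CC(=O)Oc1ccc(/C=C/C(=O)Cl)cc1 | intermediate
28 | ent-labda-8(17),13(16),14-trien-19-yl (E)-4-acetoxycinnamate | C=CC(=C)CC[C@@H]1C(=C)CC[C@@H]2[C@](C)(COC(=O)/C=C/c3ccc(OC(C)=O)cc3)CCC[C@@]12C | intermediate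
29 | (4R,5S,9R,10S)-labda-8(17),13(16),14-trien-19-yl (E)-4-hydroxycinnamate (CNP0131099.1) | C=CC(=C)CC[C@@H]1C(=C)CC[C@@H]2[C@](C)(COC(=O)/C=C/c3ccc(O)cc3)CCC[C@@]12C | target

**Step count and risk**

Total step count: 19. Longest linear sequence: 19 steps (1 → 29).

Steps most likely to fail:

Step 9. The silyloxy group may be lost from the lactone enolate by β-elimination before O-silylation, or the sigmatropic shift may be too slow in the strained trans-fused boat so that the ketene acetal is lost to hydrolysis. The fallback makes the same ring A bond by classical enolate alkylation; it sets out from 8 and comes back at 18. Hydroboration–oxidation of the allyl group of 8 (9-BBN; NaBO3) should give the primary alcohol F1, and iodination (I2, PPh3, imidazole) the iodide F2. LiN(iPr)2 (THF, −78 → 0 °C) should then close ring A by intramolecular 6-exo-tet alkylation of the ester enolate to the decalin ester F3. A second enolisation and MeI should methylate C4 from the equatorial side, away from the axial C10 methyl, to the quaternary ester F4 (axial CO2Me = C19). LiAlH4 should give the neopentyl alcohol F5, (iPr)3SiOTf/2,6-lutidine the silyl ether F6, and hydrogenolysis of the benzyl ether (H2, Pd/C) then gives 18.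

Step 7. C–H cleavage may fail at the neopentyl allylic methylene, or the C–O bond may form on the wrong face of the π-allyl so that the unreactive C1 epimer results. The fallback builds the allylic alcohol by carbonyl addition; it sets out from 5 and comes back at 10. Copper-catalysed conjugate addition of vinylmagnesium bromide (CuBr·SMe2, Me3SiCl, THF, −78 °C) to 5 should give the silyl enol ether F7, whose alkylation with BnOCH2Cl/TiCl4 gives the vinyl ketone F8. Ketalisation as in step 5 gives the ketal F9, and ozonolysis of the vinyl group (O3; Me2S) the neopentyl aldehyde F10. Addition of vinylmagnesium bromide (THF, −78 °C) and closure of the alkoxide onto the methyl ester then gives 10. The C1 epimers are separable, and the unwanted one can be equilibrated with Pd(PPh3)4 (zerovalent palladium) through the π-allyl carboxylate.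

Step 3. Facial control in the γ-protonation may be incomplete, or a racemic background isomerisation may compete, which would erode the enantiomeric purity of every later compound. The fallback is a classical resolution; it sets out from 3 and comes back at 5. Compound 3 is isomerised with Et3N to the racemic conjugated keto acid F11, which is resolved by crystallisation of its salt F12 with 1-phenylethylamine (the enantiomer that gives the less soluble salt of the R acid). Acidification liberates the (R)-keto acid F13, and Me3SiCHN2 converts it into 5.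

Further compounds
F1 | step 9 | methyl 11-benzyloxy-8,8-(ethylenedioxy)-3-hydroxy-12,13,14,15,16,17,19-heptanor-3,4-seco-ent-labdan-18-oate | c1ccccc1COC[C@@H]2C3(OCCO3)CC[C@H](CC(=O)OC)[C@@]2(C)CCCO
F2 | step 9 | methyl 11-benzyloxy-8,8-(ethylenedioxy)-3-iodo-12,13,14,15,16,17,19-heptanor-3,4-seco-ent-labdan-18-oate | c1ccccc1COC[C@@H]2C3(OCCO3)CC[C@H](CC(=O)OC)[C@@]2(C)CCCI
F3 | step 9 | methyl 11-benzyloxy-8,8-(ethylenedioxy)-12,13,14,15,16,17,19-heptanor-ent-labdan-18-oate (C4 epimers) | c1ccccc1COC[C@@H]1C3(OCCO3)CC[C@@H]2C(C(=O)OC)CCC[C@@]12C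
F4 | step 9 | methyl 11-benzyloxy-8,8-(ethylenedioxy)-12,13,14,15,16,17-hexanor-ent-labdan-19-oate | c1ccccc1COC[C@@H]1C3(OCCO3)CC[C@@H]2[C@](C)(C(=O)OC)CCC[C@@]12C
F5 | step 9 | 11-benzyloxy-8,8-(ethylenedioxy)-12,13,14,15,16,17-hexanor-ent-labdan-19-ol | c1ccccc1COC[C@@H]1C3(OCCO3)CC[C@@H]2[C@](C)(CO)CCC[C@@]12C
F6 | step 9 | 11-benzyloxy-8,8-(ethylenedioxy)-19-(triisopropylsilyloxy)-12,13,14,15,16,17-hexanor-ent-labdane | c1ccccc1COC[C@@H]1C3(OCCO3)CC[C@@H]2[C@](C)(CO[Si](C(C)C)(C(C)C)C(C)C)CCC[C@@]12C
F7 | step 7 | methyl 2-[2-methyl-4-(trimethylsilyloxy)-2-vinylcyclohex-3-en-1-yl]acetate (vinyl trans to the acetate arm) | C=C[C@]1(C)[C@@H](CC(=O)OC)CCC(O[Si](C)(C)C)=C1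
F8 | step 7 | methyl 2-[3-(benzyloxymethyl)-2-methyl-4-oxo-2-vinylcyclohexyl]acetate | c1ccccc1COC[C@@H]2C(=O)CC[C@H](CC(=O)OC)[C@@]2(C)C=C
F9 | step 7 | ethylene ketal of F8 | c1ccccc1COC[C@@H]2C3(OCCO3)CC[C@H](CC(=O)OC)[C@@]2(C)C=C
F10 | step 7 | methyl 2-[3-(benzyloxymethyl)-4,4-(ethylenedioxy)-2-formyl-2-methylcyclohexyl]acetate | c1ccccc1COC[C@@H]2C3(OCCO3)CC[C@H](CC(=O)OC)[C@@]2(C)C=O
F11 | step 3 | rac-2-(2-methyl-4-oxocyclohex-2-en-1-yl)acetic acid | O=C1CCC(CC(=O)O)C(C)=C1
F12 | step 3 | 1-phenylethylammonium (R)-2-(2-methyl-4-oxocyclohex-2-en-1-yl)acetate (the structure does not show the hand of the amine) | O=C1CC[C@H](CC(=O)[O-])C(C)=C1.CC([NH3+])c1ccccc1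
F13 | step 3 | (R)-2-(2-methyl-4-oxocyclohex-2-en-1-yl)acetic acid | O=C1CC[C@H](CC(=O)O)C(C)=C1
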